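**Retrosynthetic overview**
1. Target 15 ⇐ one-flask ozonolysis / hydride reduction of vinyl diester 13: the vinyl group becomes C9H2OH and the aryloxymalonate becomes the glycerol-2-yl ether.
2. 13 ⇐ C7–C8 bond between aldehyde 3 and the (Z)-γ-aryloxyallylborane 11. C8, an ether carbon and by nature an acceptor, reacts as an α-oxy carbanion (metalated allyl aryl ether moved onto boron), so two acceptor carbons are joined and both stereocentres (7R,8R, threo) are set in this step.
3. 3 ⇐ vanillin 1 + diethyl chloromalonate 2; allyl ether 8 ⇐ methoxyeugenol 4 (hydroboration–oxidation, then O-allylation with 7).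
4. No ring is formed: ring A comes from vanillin and ring B from methoxyeugenol.

Assumption: the SMILES is read as the threo (7R,8R) isomer (C7 = benzylic carbinol carbon, C8 = aryloxy-bearing carbon); (−)-Ipc2BOMe means the reagent made from (+)-α-pinene, with isopinocampheyl = (1R,2S,3R,5R)-2,6,6-trimethylbicyclo[3.1.1]heptan-3-yl.

**Route**

Step 1
Reactants: 1 vanillin (4-hydroxy-3-methoxybenzaldehyde); 2 diethyl chloromalonate (diethyl 2-chloropropanedioate)
Product: 3 diethyl 2-(4-formyl-2-methoxyphenoxy)propanedioate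
Conditions: K2CO3 (1.5 eq), MeCN, 60 °C
Reagents that add atoms: none
Why: Williamson-type SN2 O-alkylation in which the acidic vanillin phenoxide displaces chloride from the α-chloromalonate, installing the whole glycerol-2-yl unit at the diester oxidation level with no stereocentre involved.

Step 2
Reactants: 4 4-allyl-2,6-dimethoxyphenol (methoxyeugenol)
Product: 6 4-(3-hydroxypropyl)-2,6-dimethoxyphenol, via organoborane 5 (not isolated)
Conditions: 9-BBN (2.3 eq), THF, 0 → 25 °C; then 3 M NaOH, 30% H2O2, 0 → 25 °C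
Reagents that add atoms: hydrogen peroxide OO
Why: Brown hydroboration–oxidation, in which 9-BBN adds anti-Markovnikov to the terminal alkene (one further equivalent is taken up by the phenol O–H) and alkaline peroxide turns the primary C–B bond into the primary alcohol and frees the phenol; no stereocentre.

Step 3
Reactants: 6 4-(3-hydroxypropyl)-2,6-dimethoxyphenol; 7 allyl bromide
Product: 8 3-[3,5-dimethoxy-4-(prop-2-en-1-yloxy)phenyl]propan-1-ol
Conditions: K2CO3 (2 eq), DMF, 40 °C
Reagents that add atoms: none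
Why: Williamson etherification that is selective for the phenol because carbonate ionises only the phenol (pKa about 10) and not the primary alcohol; no stereocentre.

Step 4
Reactants: 8 3-[3,5-dimethoxy-4-(prop-2-en-1-yloxy)phenyl]propan-1-ol; 3 diethyl 2-(4-formyl-2-methoxyphenoxy)propanedioate
Product: 13 diethyl 2-{4-[(1R,2R)-1-hydroxy-2-[4-(3-hydroxypropyl)-2,6-dimethoxyphenoxy]but-3-en-1-yl]-2-methoxyphenoxy}propanedioate, via silyl ether 9 (not isolated), via allyllithium 10 (not isolated), via allylborane 11 (not isolated), via borinate 12 (not isolated)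
Conditions: 8 (1.3 eq), n-BuLi (1.3 eq), THF, −78 °C; TMSCl (1.3 eq), −78 → 0 °C; sec-BuLi (1.35 eq), −78 °C, 30 min; (−)-Ipc2BOMe (1.5 eq), −78 °C, 1 h; BF3·OEt2 (1.8 eq); 3 (1.0 eq), −78 °C, 4 h; then pH 7 buffer, MeOH, 30% H2O2, 0 → 25 °C; aq. citric acid wash
Reagents that add atoms: none
Why: Brown asymmetric γ-alkoxyallylboration, in which the transiently silylated allyl ether is deprotonated to the chelated (Z)-1-aryloxyallyllithium (an α-oxy carbanion, so the ether carbon C8 becomes the donor), boron is attached at the CH2 terminus, and the (Z)-allylborane adds to the Si face of aldehyde 3 through a chair Zimmerman–Traxler transition state (aryl equatorial, aryloxy axial), which fixes the syn (threo) relationship and, through the (+)-α-pinene-derived isopinocampheyl groups, the (1R,2R) configuration.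

Step 5
Reactants: 13 diethyl 2-{4-[(1R,2R)-1-hydroxy-2-[4-(3-hydroxypropyl)-2,6-dimethoxyphenoxy]but-3-en-1-yl]-2-methoxyphenoxy}propanedioate
Product: 15 (1R,2R)-1-{4-[(1,3-dihydroxypropan-2-yl)oxy]-3-methoxyphenyl}-2-[4-(3-hydroxypropyl)-2,6-dimethoxyphenoxy]propane-1,3-diol, via aldehyde 14 (not isolated)
Conditions: O3, CH2Cl2/MeOH 4:1, Sudan Red 7B end-point, −78 °C; then NaBH4 (4 eq), −78 → 0 °C; then LiBH4 (8 eq), THF, 0 → 25 °C; aq. NH4Cl
Reagents that add atoms: ozone O=[O+][O-]
Why: Criegee ozonolysis of the only C=C bond with hydride reduction in the same flask, in which NaBH4 reduces the peroxidic products and the configurationally labile α-aryloxy aldehyde 14 at low temperature before C8 can epimerise and LiBH4 then reduces both malonate esters to the 1,3-diol, so C7 and C8 are untouched and no new stereocentre is made.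

**Compound list**
1 | vanillin (4-hydroxy-3-methoxybenzaldehyde) | COc1cc(C=O)ccc1O | starting material
2 | diethyl chloromalonate (diethyl 2-chloropropanedioate) | CCOC(=O)C(Cl)C(=O)OCC | starting material
3 | diethyl 2-(4-formyl-2-methoxyphenoxy)propanedioate | CCOC(=O)C(Oc1ccc(C=O)cc1OC)C(=O)OCC | intermediate
4 | 4-allyl-2,6-dimethoxyphenol (methoxyeugenol) | COc1cc(CC=C)cc(OC)c1O | starting material
5 | 9-{3-[4-(9-borabicyclo[3.3.1]nonan-9-yloxy)-3,5-dimethoxyphenyl]propyl}-9-borabicyclo[3.3.1]nonane | COc1cc(CCCB2C3CCCC2CCC3)cc(OC)c1OB1C2CCCC1CCC2 | intermediate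
6 | 4-(3-hydroxypropyl)-2,6-dimethoxyphenol (dihydrosinapyl alcohol) | COc1cc(CCCO)cc(OC)c1O | intermediate
7 | allyl bromide (3-bromoprop-1-ene) | C=CCBr | starting material
8 | 3-[3,5-dimethoxy-4-(prop-2-en-1-yloxy)phenyl]propan-1-ol | C=CCOc1c(OC)cc(CCCO)cc1OC | intermediate
9 | {3-[3,5-dimethoxy-4-(prop-2-en-1-yloxy)phenyl]propoxy}trimethylsilane | C=CCOc1c(OC)cc(CCCO[Si](C)(C)C)cc1OC | intermediate
10 | [(2Z)-3-{2,6-dimethoxy-4-[3-(trimethylsilyloxy)propyl]phenoxy}prop-2-en-1-yl]lithium (chelated 1-aryloxyallyl anion) | [Li]C/C=C\Oc1c(OC)cc(CCCO[Si](C)(C)C)cc1OC | intermediate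
11 | [(2Z)-3-{2,6-dimethoxy-4-[3-(trimethylsilyloxy)propyl]phenoxy}prop-2-en-1-yl]bis[(1R,2S,3R,5R)-isopinocampheyl]borane | B(C/C=C\Oc1c(OC)cc(CCCO[Si](C)(C)C)cc1OC)([C@@H]1C[C@@H]2C[C@H]([C@H]1C)C2(C)C)[C@@H]1C[C@@H]2C[C@H]([C@H]1C)C2(C)C | intermediate
12 | diethyl 2-{4-[(1R,2R)-1-[bis(isopinocampheyl)boranyloxy]-2-{2,6-dimethoxy-4-[3-(trimethylsilyloxy)propyl]phenoxy}but-3-en-1-yl]-2-methoxyphenoxy}propanedioate | COc1cc([C@@H](OB([C@@H]2C[C@@H]3C[C@H]([C@H]2C)C3(C)C)[C@@H]2C[C@@H]3C[C@H]([C@H]2C)C3(C)C)[C@@H](C=C)Oc2c(OC)cc(CCCO[Si](C)(C)C)cc2OC)ccc1OC(C(=O)OCC)C(=O)OCC | intermediate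
13 | diethyl 2-{4-[(1R,2R)-1-hydroxy-2-[4-(3-hydroxypropyl)-2,6-dimethoxyphenoxy]but-3-en-1-yl]-2-methoxyphenoxy}propanedioate | COc1cc([C@@H](O)[C@@H](C=C)Oc2c(OC)cc(CCCO)cc2OC)ccc1OC(C(=O)OCC)C(=O)OCC | intermediate
14 | diethyl 2-{4-[(1R,2S)-1-hydroxy-2-[4-(3-hydroxypropyl)-2,6-dimethoxyphenoxy]-3-oxopropyl]-2-methoxyphenoxy}propanedioate | COc1cc([C@@H](O)[C@@H](C=O)Oc2c(OC)cc(CCCO)cc2OC)ccc1OC(C(=O)OCC)C(=O)OCC | intermediate
15 | (1R,2R)-1-{4-[(1,3-dihydroxypropan-2-yl)oxy]-3-methoxyphenyl}-2-[4-(3-hydroxypropyl)-2,6-dimethoxyphenoxy]propane-1,3-diol | COc1cc([C@@H](O)[C@@H](CO)Oc2c(OC)cc(CCCO)cc2OC)ccc1OC(CO)CO | target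

**Totals**
Total step count: 5. Longest linear sequence: 4 steps (4 → 6 → 8 → 13 → 15; steps 2, 3, 4, 5).

**Steps most likely to fail, with fallbacks**

Step 4 (key coupling). Risks:
- The hindered, electron-rich aryl allyl ether may lithiate sluggishly or at the ring.
- The route relies on the transient silyl ether.
- The acidic malonate C–H and the esters of 3 must stay inert towards the allylborane mixture.
- The enantiomeric excess of this reagent class is usually about 90%, not complete.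

Fallback: it sets out from 6 (and uses 3) and comes back to the route at 15. Phenol 6 is O-alkylated with (S)-4-benzyl-3-(chloroacetyl)-1,3-oxazolidin-2-one (K2CO3, NaI, acetone) to give (4S)-4-benzyl-3-{[4-(3-hydroxypropyl)-2,6-dimethoxyphenoxy]acetyl}-1,3-oxazolidin-2-one F1. Its Z-boron enolate (Bu2BOTf 2.2 eq, i-Pr2NEt, CH2Cl2, −78 °C; the extra equivalent masks the free hydroxyl as a borinate) adds to 3 in an Evans syn-aldol reaction. This gives diethyl 2-{4-[(1R,2S)-3-[(4S)-4-benzyl-2-oxo-1,3-oxazolidin-3-yl]-1-hydroxy-2-[4-(3-hydroxypropyl)-2,6-dimethoxyphenoxy]-3-oxopropyl]-2-methoxyphenoxy}propanedioate F2. LiBH4 in THF/MeOH then removes the auxiliary reductively and reduces both ethyl esters in the same operation, giving 15.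

Step 5 (ozonolysis / reduction). Risks:
- Ozone may attack the two electron-rich arenes.
- Aldehyde 14 can epimerise at C8 or undergo retro-aldol cleavage.
- The malonate reduction can be accompanied by elimination.

Fallback: it sets out from 13 and comes back at 14. Dihydroxylation of the vinyl group (K2OsO4·2H2O 2 mol %, NMO, acetone/water) gives diethyl 2-{4-[(1R,2S)-1,3,4-trihydroxy-2-[4-(3-hydroxypropyl)-2,6-dimethoxyphenoxy]butyl]-2-methoxyphenoxy}propanedioate F3 (both C3 epimers). NaIO4 in THF/pH 7 buffer at 0 °C cleaves the terminal diol to 14, which is reduced at once with NaBH4 and then LiBH4 as in the route.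

Step 1 (chloromalonate alkylation). Risks:
- The chloromalonate can enolise and attack the aldehyde (Darzens-type) or transfer halogen.
- The weakly nucleophilic vanillin phenoxide may react slowly.

Fallback: it sets out from 1 and comes back at 3. Diazo transfer to diethyl malonate (4-acetamidobenzenesulfonyl azide, Et3N, MeCN) gives diethyl 2-diazopropanedioate F4. Rh2(OAc)4 (1 mol %) in CH2Cl2 at 40 °C generates the rhodium carbenoid, which inserts into the phenol O–H bond of vanillin to give 3 under neutral conditions.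

**Further compounds**
F1 | step 4 | (4S)-4-benzyl-3-{[4-(3-hydroxypropyl)-2,6-dimethoxyphenoxy]acetyl}-1,3-oxazolidin-2-one | O=C1N(C(=O)COc2c(OC)cc(CCCO)cc2OC)[C@@H](Cc2ccccc2)CO1
F2 | step 4 | diethyl 2-{4-[(1R,2S)-3-[(4S)-4-benzyl-2-oxo-1,3-oxazolidin-3-yl]-1-hydroxy-2-[4-(3-hydroxypropyl)-2,6-dimethoxyphenoxy]-3-oxopropyl]-2-methoxyphenoxy}propanedioate | COc1cc([C@@H](O)[C@@H](C(=O)N2[C@@H](Cc3ccccc3)COC2=O)Oc2c(OC)cc(CCCO)cc2OC)ccc1OC(C(=O)OCC)C(=O)OCC
F3 | step 5 | diethyl 2-{4-[(1R,2S)-1,3,4-trihydroxy-2-[4-(3-hydroxypropyl)-2,6-dimethoxyphenoxy]butyl]-2-methoxyphenoxy}propanedioate (both C3 epimers) | COc1cc([C@@H](O)[C@@H](C(O)CO)Oc2c(OC)cc(CCCO)cc2OC)ccc1OC(C(=O)OCC)C(=O)OCC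
F4 | step 1 | diethyl 2-diazopropanedioate | CCOC(=O)C(=[N+]=[N-])C(=O)OCC
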